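The cyclobutane is split into two cis-locked two-carbon units. C1–C2, carrying the cis-carboxyl groups, is maleic anhydride. C3–C4, the two quaternary carbons that each carry a methyl and a pyranone and hold the pyranones cis, is the ring alkene of 2,5-dimethoxy-2,3,4,5-tetramethyl-2,5-dihydrofuran, a ring-locked (Z)-enedione whose ketal carbons become C6 of the two pyranone rings. One sensitised [2+2] photocycloaddition forms the C2–C3 and C1–C4 bonds, closes the cyclobutane and sets all four stereocentres as the meso cis-anti-cis array. The temporary dihydrofuran ring is then hydrolysed to a cis-diacetyl unit, from which both pyranones are grown at once.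

Key step: step 3

Remark: the target is a meso compound (mirror plane through the midpoints of C1–C2 and C3–C4), so only relative configuration has to be controlled. Cyclobutane numbering: C1/C2 carry the carboxyl groups, C3/C4 are the quaternary carbons.

Step 1
Reactants: 1 3,4-dimethylhexane-2,5-dione (commercial mixture of diastereomers)
Product: 2 2,3,4,5-tetramethylfuran
Conditions: TsOH·H2O (cat.), toluene, reflux, Dean–Stark
Reagents that add atoms: none
Why: Paal–Knorr cyclodehydration of a 1,4-diketone; both diastereomers should converge on the same achiral furan.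

Step 2
Reactants: 2 2,3,4,5-tetramethylfuran
Product: 3 2,5-dimethoxy-2,3,4,5-tetramethyl-2,5-dihydrofuran (cis/trans mixture at C2/C5)
Conditions: Br2 (1 equiv), Na2CO3 (2 equiv), MeOH, −40 °C to 0 °C
Reagents that add atoms: methanol, CO
Why: Clauson-Kaas oxidative 2,5-dimethoxylation of a furan should leave the C3=C4 bond as an isolated ring alkene that is a Z-locked, masked 3,4-dimethylhex-3-ene-2,5-dione; the ketal configuration is irrelevant because both ketal carbons later become carbonyl carbons.

Step 3
Reactants: 3 2,5-dimethoxy-2,3,4,5-tetramethyl-2,5-dihydrofuran (1.5 equiv); 4 maleic anhydride (freshly sublimed)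
Product: 5 8,10-dimethoxy-1,7,8,10-tetramethyl-4,9-dioxatricyclo[5.3.0.0(2,6)]decane-3,5-dione, cis-anti-cis (anhydride ring and dimethoxytetrahydrofuran ring on opposite faces of the cyclobutane; mixture at C8/C10)
Conditions: hν (λ > 300 nm, Pyrex), acetophenone (sens.), MeCN, 10 °C, degassed
Reagents that add atoms: none
Why: Triplet-sensitised [2+2] photocycloaddition, the reaction type known for maleic anhydride with cyclopentene or 2,5-dihydrofuran: triplet maleic anhydride adds to the ring C=C bond of 3 to give a triplet 1,4-biradical, which after intersystem crossing collapses to the cyclobutane. The four-membered ring is thus closed by a stepwise cycloaddition, the second C–C bond forming by radical recombination within the biradical. Both five-membered rings can only be cis-fused to the new ring, so the anhydride holds the two future carboxyl groups cis and the dihydrofuran holds the two future acyl carbons cis. The biradical should close with the anhydride carbonyls next to the small methyl groups and away from the quaternary ketal carbons, giving the cis-anti-cis adduct and with it all four stereocentres of the target. The step needs cross-addition to outrun dimerisation of maleic anhydride and allylic hydrogen abstraction; excess alkene, low temperature and acid-free anhydride (which also keeps the ketal intact) are meant to secure this.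

Step 4
Reactants: 5 cis-anti-cis photoadduct
Product: 7 6,7-diacetyl-6,7-dimethyl-3-oxabicyclo[3.2.0]heptane-2,4-dione (meso; acetyl groups mutually cis and trans to the anhydride ring), via diacetyl diacid 6 (not isolated)
Conditions: 1 M HCl, THF, rt; evaporate (toluene azeotrope); then Ac2O, 60 °C
Reagents that add atoms: water, O
Why: Acid hydrolysis of the cyclic bis-ketal should release both methyl ketones (and open the anhydride), and acetic anhydride then re-closes the cis-diacid to the cyclic anhydride; the quaternary α-carbons exclude epimerisation and furan formation.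

Step 5
Reactants: 7 diacetyl anhydride
Product: 8 6,7-dimethyl-6,7-bis[1-(trimethylsilyloxy)ethenyl]-3-oxabicyclo[3.2.0]heptane-2,4-dione
Conditions: TMSOTf (2.3 equiv), Et3N (3 equiv), CH2Cl2, 0 °C; pentane extraction, no aqueous work-up
Reagents that add atoms: trimethylsilyl trifluoromethanesulfonate, C[Si](C)(C)OS(=O)(=O)C(F)(F)F
Why: Soft enolisation/silylation; each ketone can enolise only toward its CH3 group (the other α-carbon is quaternary), so a single bis-silyl enol ether should form, and the cis-fused anhydride cannot change configuration.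

Step 6
Reactants: 8 bis-silyl enol ether; 9 methylmalonyl dichloride (2.1 equiv)
Product: 10 6,7-bis(4-hydroxy-3-methyl-2-oxo-2H-pyran-6-yl)-6,7-dimethyl-3-oxabicyclo[3.2.0]heptane-2,4-dione
Conditions: Et2O, −78 °C to rt; evaporate, triturate (no aqueous work-up)
Reagents that add atoms: none
Why: Pyranone annulation of silyl enol ethers with a malonyl dichloride: C-acylation of each enol ether (loss of Me3SiCl) followed by closure of the enol oxygen onto the second acyl chloride should build both 4-hydroxy-3-methyl-2-pyranone rings in one operation; no stereocentre is formed or touched.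

Step 7
Reactants: 10 bis(hydroxypyranone) anhydride
Product: 11 6,7-bis(4-methoxy-3-methyl-2-oxo-2H-pyran-6-yl)-6,7-dimethyl-3-oxabicyclo[3.2.0]heptane-2,4-dione
Conditions: CH2N2 (slight excess), Et2O/THF, 0 °C
Reagents that add atoms: diazomethane, C=[N+]=[N-]
Why: O-methylation of the acidic 4-hydroxy-2-pyranone (a vinylogous acid) with diazomethane should give mainly the 4-methoxy-2-pyranone under neutral, alcohol-free conditions that the anhydride tolerates.

Step 8
Reactants: 11 bis(methoxypyranone) anhydride
Product: 12 (1R,2S,3R,4S)-3,4-bis(4-methoxy-3-methyl-2-oxo-2H-pyran-6-yl)-3,4-dimethylcyclobutane-1,2-dicarboxylic acid (meso; CNP0574758.1)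
Conditions: H2O, THF, 40 °C
Reagents that add atoms: water, O
Why: Neutral hydrolysis of the cyclic anhydride should give the cis-diacid without base, so neither epimerisation at C1/C2 nor opening of the pyranones is expected.

Compound list
1 | 3,4-dimethylhexane-2,5-dione | CC(=O)C(C)C(C)C(C)=O | starting material
2 | 2,3,4,5-tetramethylfuran | Cc1oc(C)c(C)c1C | intermediate
3 | 2,5-dimethoxy-2,3,4,5-tetramethyl-2,5-dihydrofuran (cis/trans mixture) | COC1(C)OC(C)(OC)C(C)=C1C | intermediate
4 | maleic anhydride | O=C1OC(=O)C=C1 | starting material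
5 | 8,10-dimethoxy-1,7,8,10-tetramethyl-4,9-dioxatricyclo[5.3.0.0(2,6)]decane-3,5-dione, cis-anti-cis (ketal carbons unassigned) | COC1(C)[C@@]2(C)[C@@H]3C(=O)OC(=O)[C@@H]3[C@@]2(C)C(C)(OC)O1 | intermediate
6 | (1R,2S,3R,4S)-3,4-diacetyl-3,4-dimethylcyclobutane-1,2-dicarboxylic acid (formed in the flask in step 4) | CC(=O)[C@@]1(C)[C@H](C(=O)O)[C@H](C(=O)O)[C@@]1(C)C(C)=O | intermediate
7 | 6,7-diacetyl-6,7-dimethyl-3-oxabicyclo[3.2.0]heptane-2,4-dione (acetyls cis, anti to the anhydride ring) | CC(=O)[C@@]1(C)[C@@H]2C(=O)OC(=O)[C@@H]2[C@@]1(C)C(C)=O | intermediate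
8 | 6,7-dimethyl-6,7-bis[1-(trimethylsilyloxy)ethenyl]-3-oxabicyclo[3.2.0]heptane-2,4-dione | C=C(O[Si](C)(C)C)[C@@]1(C)[C@@H]2C(=O)OC(=O)[C@@H]2[C@@]1(C)C(=C)O[Si](C)(C)C | intermediate
9 | methylmalonyl dichloride | CC(C(=O)Cl)C(=O)Cl | starting material
10 | 6,7-bis(4-hydroxy-3-methyl-2-oxo-2H-pyran-6-yl)-6,7-dimethyl-3-oxabicyclo[3.2.0]heptane-2,4-dione | Oc1cc([C@@]2(C)[C@@H]3C(=O)OC(=O)[C@@H]3[C@@]2(C)c2cc(O)c(C)c(=O)o2)oc(=O)c1C | intermediate
11 | 6,7-bis(4-methoxy-3-methyl-2-oxo-2H-pyran-6-yl)-6,7-dimethyl-3-oxabicyclo[3.2.0]heptane-2,4-dione | COc1cc([C@@]2(C)[C@@H]3C(=O)OC(=O)[C@@H]3[C@@]2(C)c2cc(OC)c(C)c(=O)o2)oc(=O)c1C | intermediate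
12 | (1R,2S,3R,4S)-3,4-bis(4-methoxy-3-methyl-2-oxo-2H-pyran-6-yl)-3,4-dimethylcyclobutane-1,2-dicarboxylic acid (meso) | COc1cc([C@@]2(C)[C@H](C(=O)O)[C@H](C(=O)O)[C@@]2(C)c2cc(OC)c(C)c(=O)o2)oc(=O)c1C | target

Total step count: 8. Longest linear sequence: 8 steps (1 → 12).

Steps most likely to fail

Step 3. Triplet maleic anhydride may dimerise or abstract allylic hydrogen from the four methyl groups faster than it adds to the hindered, electron-rich tetrasubstituted alkene, and traces of acid may open the ketal before the cycloaddition. The fallback sets out from 4 and comes back at 7; it masks the cis-diacetyl unit as an acid-stable cyclobutene instead of a ketal and unmasks it by oxidative cleavage. Compound 4 would be irradiated under the same sensitisation with cis-3,4-dichloro-1,2,3,4-tetramethylcyclobut-1-ene (CC1=C(C)C(C)(Cl)C1(C)Cl, a known one-step product of 2-butyne and Cl2). This should give the exo adduct 5,6-dichloro-1,4,5,6-tetramethylbicyclo[2.2.0]hexane-2,3-dicarboxylic anhydride F1. Zn dust (Me3SiCl-activated, THF, reflux) should remove both chlorines to give 1,4,5,6-tetramethylbicyclo[2.2.0]hex-5-ene-2,3-dicarboxylic anhydride F2. Ozonolysis (O3, CH2Cl2, −78 °C; then Me2S) of the tetrasubstituted cyclobutene bond should then deliver 7 with the acetyl groups cis and anti to the anhydride.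

Step 6. Hydrogen chloride released by the first lactonisation may protodesilylate the second enol ether, or the diacid chloride may O-acylate or oligomerise, so that only one pyranone ring forms. The fallback sets out from 8 and comes back at 10, separating C-acylation from ring closure. ZnCl2-mediated C-acylation of both enol ethers with tert-butyl 3-chloro-2-methyl-3-oxopropanoate (CH2Cl2, 0 °C) should give di-tert-butyl 5,5'-(6,7-dimethyl-2,4-dioxo-3-oxabicyclo[3.2.0]heptane-6,7-diyl)bis(2-methyl-3,5-dioxopentanoate) F3. Trifluoroacetic acid/trifluoroacetic anhydride (rt) should then cleave the tert-butyl esters and lactonise both triketide arms to 10, while keeping the anhydride closed.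

Step 7. Methylation may occur in part at the ring carbonyl oxygen (giving the 2-methoxy-4-pyranone isomer), and diazomethane or moisture may attack the anhydride. The fallback sets out from 10 and comes back at 12, giving up chemoselective methylation for global methylation and a selective ester cleavage. Hydrolysis (H2O, THF) should give 3,4-bis(4-hydroxy-3-methyl-2-oxo-2H-pyran-6-yl)-3,4-dimethylcyclobutane-1,2-dicarboxylic acid F4. Me2SO4/K2CO3 in acetone (reflux), the standard 4-O-selective conditions, should give dimethyl 3,4-bis(4-methoxy-3-methyl-2-oxo-2H-pyran-6-yl)-3,4-dimethylcyclobutane-1,2-dicarboxylate F5. Me3SnOH (1,2-dichloroethane, 80 °C) should then cleave the two methyl esters under neutral conditions to 12.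

Further compounds
F1 | step 3 | 5,6-dichloro-1,4,5,6-tetramethylbicyclo[2.2.0]hexane-2,3-dicarboxylic anhydride (exo; C–Cl centres unassigned) | CC1(Cl)[C@@]2(C)[C@@H]3C(=O)OC(=O)[C@@H]3[C@@]2(C)C1(C)Cl
F2 | step 3 | 1,4,5,6-tetramethylbicyclo[2.2.0]hex-5-ene-2,3-dicarboxylic anhydride (exo) | CC1=C(C)[C@@]2(C)[C@@H]3C(=O)OC(=O)[C@@H]3[C@]21C
F3 | step 6 | di-tert-butyl 5,5'-(6,7-dimethyl-2,4-dioxo-3-oxabicyclo[3.2.0]heptane-6,7-diyl)bis(2-methyl-3,5-dioxopentanoate) | CC(C(=O)OC(C)(C)C)C(=O)CC(=O)[C@@]1(C)[C@@H]2C(=O)OC(=O)[C@@H]2[C@@]1(C)C(=O)CC(=O)C(C)C(=O)OC(C)(C)C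
F4 | step 7 | 3,4-bis(4-hydroxy-3-methyl-2-oxo-2H-pyran-6-yl)-3,4-dimethylcyclobutane-1,2-dicarboxylic acid | Oc1cc([C@@]2(C)[C@H](C(=O)O)[C@H](C(=O)O)[C@@]2(C)c2cc(O)c(C)c(=O)o2)oc(=O)c1C
F5 | step 7 | dimethyl 3,4-bis(4-methoxy-3-methyl-2-oxo-2H-pyran-6-yl)-3,4-dimethylcyclobutane-1,2-dicarboxylate | COc1cc([C@@]2(C)[C@H](C(=O)OC)[C@H](C(=O)OC)[C@@]2(C)c2cc(OC)c(C)c(=O)o2)oc(=O)c1C
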